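## Retrosynthetic overview

1. The tetramic acid is closed last by Lacey–Dieckmann condensation on a 17-membered β-ketoamide macrolactam, which comes from intramolecular amine capture of an acylketene released from a dioxinone.
2. Both side arms are attached to a ring C aldehyde/ester by Horner–Wadsworth–Emmons reactions: the Z-enamide from an L-ornithine diphenylphosphonoacetamide, the E-enone from a dioxinone phosphonate.
3. Ring C (formed second) comes from a reductive Michael cyclization of an enal onto an enoate held cis on ring B.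
4. Rings A and B (formed together, first) come from an endo intramolecular Diels–Alder reaction of an (E,E,E)-trienal whose three-atom tether carries the two ring A stereocentres.
5. The tether stereocentres come from a dianionic ester-enolate Claisen rearrangement of (Z)-crotyl (S)-3-hydroxybutanoate; the carbinol carbon ends as the acetyl C=O, and the amino acid centre is bought as L-ornithine.

Assumption: starting materials 1, 2, 8, 20 and 26 and all named reagents are catalogue chemicals; the target is drawn as the enol tautomer given in the SMILES.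

## Route

Step 1
Reactants: 1 ethyl (3S)-3-hydroxybutanoate; 2 (Z)-but-2-en-1-ol
Product: 3 (Z)-but-2-en-1-yl (3S)-3-hydroxybutanoate
Conditions: Ti(OEt)4 (5 mol%), 2 (4 equiv, neat), 100 °C, EtOH distilled off
Reagents that add atoms: none
Why: Ti(OEt)4-catalysed transesterification exchanges the alkoxy group under neutral conditions, so the β-hydroxy stereocentre is untouched.

Step 2
Reactants: 3 (Z)-but-2-en-1-yl (3S)-3-hydroxybutanoate
Product: 4 (2S,3R)-2-[(1S)-1-hydroxyethyl]-3-methylpent-4-enoic acid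
Conditions: LiN(i-Pr)2 (2.3 equiv), THF, −78 °C → 25 °C, then 50 °C, 4 h; 1 M HCl
Reagents that add atoms: none
Why: Dianionic ester-enolate Claisen [3,3]-sigmatropic rearrangement: the Li-chelated Z(O)-enolate is attacked anti to the carbinol methyl (Fráter–Seebach-type 1,2-induction) through a chair with the Z-crotyl methyl axial, which sets C2 (S) and C3 (R).

Step 3
Reactants: 4 (2S,3R)-2-[(1S)-1-hydroxyethyl]-3-methylpent-4-enoic acid
Product: 6 (3S,4R)-3-[(1S)-1-hydroxyethyl]-4-methyloxan-2-one, via dihydroxy acid 5 (not isolated)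
Conditions: 9-borabicyclo[3.3.1]nonane (3.3 equiv), THF, 0 °C → rt; NaOH, H2O2, 0 °C → rt; HCl to pH 2; p-toluenesulfonic acid (cat.), CH2Cl2, rt
Reagents that add atoms: hydrogen peroxide (OO)
Why: Anti-Markovnikov hydroboration–oxidation of the only alkene gives a δ-hydroxy acid that lactonizes to the six-membered ring on acidification, with no stereocentre involved.

Step 4
Reactants: 6 (3S,4R)-3-[(1S)-1-hydroxyethyl]-4-methyloxan-2-one
Product: 7 (3S,4R)-4-methyl-3-[(1S)-1-(triethylsilyloxy)ethyl]oxan-2-one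
Conditions: Et3SiCl, imidazole, DMF, 0 °C → rt
Reagents that add atoms: chlorotriethylsilane (CC[Si](Cl)(CC)CC)
Why: Silylation of the secondary alcohol blocks retro-aldol and oxa-Michael pathways in the aldehyde and enal stages that follow.

Step 5
Reactants: 8 methyl (2E,4E)-hexa-2,4-dienoate
Product: 9 methyl (2E,4E)-6-bromohexa-2,4-dienoate
Conditions: N-bromosuccinimide, dibenzoyl peroxide (5 mol%), PhCl, 85 °C
Reagents that add atoms: N-bromosuccinimide (O=C1CCC(=O)N1Br)
Why: Wohl–Ziegler radical bromination occurs at the terminal methyl because the pentadienyl-type radical is captured at the end that keeps the dienoate conjugated.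

Step 6
Reactants: 9 methyl (2E,4E)-6-bromohexa-2,4-dienoate
Product: 10 methyl (2E,4E)-6-(diethoxyphosphoryl)hexa-2,4-dienoate
Conditions: P(OEt)3, neat, 120 °C
Reagents that add atoms: triethyl phosphite (CCOP(OCC)OCC)
Why: Michaelis–Arbuzov reaction of the primary allylic bromide gives the vinylogous phosphonoacetate.

Step 7
Reactants: 7 (3S,4R)-4-methyl-3-[(1S)-1-(triethylsilyloxy)ethyl]oxan-2-one; 10 methyl (2E,4E)-6-(diethoxyphosphoryl)hexa-2,4-dienoate
Product: 12 methyl (2E,4E,6E,8R,9R)-11-hydroxy-9-methyl-8-[(1S)-1-(triethylsilyloxy)ethyl]undeca-2,4,6-trienoate, via lactol 11 (not isolated)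
Conditions: i-Bu2AlH (1.1 equiv), THF, −78 °C; then 10 (1.6 equiv)/LiN(SiMe3)2 (1.5 equiv), THF, −78 °C → rt; aq. KNaC4H4O6
Reagents that add atoms: none
Why: One-pot lactone half-reduction and Horner–Wadsworth–Emmons olefination: the aluminium lactolate opens to the aldehyde, which the stabilized phosphonate anion converts E-selectively into the trienoate while releasing the primary alcohol.

Step 8
Reactants: 12 methyl (2E,4E,6E,8R,9R)-11-hydroxy-9-methyl-8-[(1S)-1-(triethylsilyloxy)ethyl]undeca-2,4,6-trienoate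
Product: 14 methyl (2E,4E,6E,8R,9R,11E)-9-methyl-13-oxo-8-[(1S)-1-(triethylsilyloxy)ethyl]trideca-2,4,6,11-tetraenoate, via aldehyde 13 (not isolated)
Conditions: PhI(OAc)2 (1.1 equiv), 2,2,6,6-tetramethylpiperidin-1-oxyl (10 mol%), CH2Cl2, rt; then Ph3P=CHCHO (1.4 equiv), 40 °C
Reagents that add atoms: (triphenylphosphoranylidene)acetaldehyde (O=CC=P(c1ccccc1)(c1ccccc1)c1ccccc1)
Why: Nitroxyl-catalysed oxidation of the primary alcohol followed in the same flask by Wittig reaction with the stabilized ylide gives the (E)-enal dienophile.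

Step 9
Reactants: 14 methyl (2E,4E,6E,8R,9R,11E)-9-methyl-13-oxo-8-[(1S)-1-(triethylsilyloxy)ethyl]trideca-2,4,6,11-tetraenoate
Product: 15 trans-fused hydrindene aldehyde (rings A and B)
Conditions: Me2AlCl (1.5 equiv), CH2Cl2, −78 → −30 °C; cold 1 M HCl
Reagents that add atoms: none
Why: Lewis acid-promoted intramolecular Diels–Alder [4+2] cycloaddition: the endo (CHO) transition state gives the trans ring fusion and the bulky silyloxyethyl group on the tether carbon next to the diene sits pseudo-equatorial, so the step 2 stereocentres fix all four new ring B stereocentres.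

Step 10
Reactants: 15 trans-fused hydrindene aldehyde (rings A and B)
Product: 16 hydrindene enal–enoate
Conditions: Ph3P=CHCHO (2 equiv), PhMe, 80 °C
Reagents that add atoms: (triphenylphosphoranylidene)acetaldehyde (O=CC=P(c1ccccc1)(c1ccccc1)c1ccccc1)
Why: Wittig two-carbon homologation with the stabilized ylide gives the (E)-enal without epimerizing the ring carbon.

Step 11
Reactants: 16 hydrindene enal–enoate
Product: 17 tricyclic aldehyde–ester (rings A, B and C)
Conditions: diethyl 2,6-dimethyl-1,4-dihydropyridine-3,5-dicarboxylate (1.2 equiv), pyrrolidine/CF3CO2H (20 mol% each), THF, rt → 40 °C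
Reagents that add atoms: none
Why: Reductive Michael cyclization: iminium conjugate reduction by the Hantzsch ester gives an enamine that closes ring C by 5-exo Michael addition onto the enoate, placing the CH2CO2Me arm on the convex face while the epimerizable formyl group settles trans to it.

Step 12
Reactants: 17 tricyclic aldehyde–ester (rings A, B and C)
Product: 19 lactol diol, via silyl lactol 18 (not isolated)
Conditions: i-Bu2AlH (2.5 equiv), CH2Cl2, −78 °C; then 1 M HCl/THF, rt, 1 h
Reagents that add atoms: none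
Why: Hydride reduces the aldehyde to the alkoxide and the ester to the aldehyde level, which collapse to a six-membered lactol that differentiates the two arms, and the acidic work-up removes the triethylsilyl group.

Step 13
Reactants: 20 Nα-Boc-L-ornithine
Product: 21 Nα-Boc-Nδ-(bromoacetyl)-L-ornithine
Conditions: N-succinimidyl bromoacetate (1.05 equiv), NaHCO3 (2 equiv), THF/H2O, 0 °C → rt; HCl to pH 3
Reagents that add atoms: N-succinimidyl bromoacetate (O=C(CBr)ON1C(=O)CCC1=O)
Why: The active ester acylates the free δ-amine much faster than the bromide is displaced, and the α-centre is not involved.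

Step 14
Reactants: 21 Nα-Boc-Nδ-(bromoacetyl)-L-ornithine
Product: 22 methyl Nα-Boc-Nδ-(bromoacetyl)-L-ornithinate
Conditions: Me3SiCHN2, PhMe/MeOH, 0 °C
Reagents that add atoms: (trimethylsilyl)diazomethane (C[Si](C)(C)C=[N+]=[N-])
Why: Diazoalkane esterification of the acid is neutral and fast, so neither the bromoacetamide nor the α-stereocentre is affected.

Step 15
Reactants: 22 methyl Nα-Boc-Nδ-(bromoacetyl)-L-ornithinate
Product: 23 methyl Nα-Boc-Nδ-[2-(diphenoxyphosphoryl)acetyl]-L-ornithinate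
Conditions: (PhO)2P(O)H, Et3N, CH2Cl2, 0 °C → rt
Reagents that add atoms: diphenyl phosphite (O=[PH](Oc1ccccc1)Oc1ccccc1)
Why: Michaelis–Becker-type P-alkylation of diphenyl phosphite by the α-bromoamide gives the Ando-type diaryl phosphonoacetamide.

Step 16
Reactants: 19 lactol diol; 23 methyl Nα-Boc-Nδ-[2-(diphenoxyphosphoryl)acetyl]-L-ornithinate
Product: 24 (Z)-enamide diol
Conditions: 23 (1.5 equiv), NaN(SiMe3)2 (1.45 equiv), THF, −78 °C; then 19, −78 → 0 °C
Reagents that add atoms: none
Why: Ando-type Z-selective Horner–Wadsworth–Emmons olefination: the diaryl phosphonate anion reacts with the hydroxy aldehyde in equilibrium with the lactol to give the (Z)-enamide and frees the primary alcohol.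

Step 17
Reactants: 24 (Z)-enamide diol
Product: 25 keto aldehyde
Conditions: Dess–Martin periodinane (2.6 equiv), CH2Cl2, 0 °C → rt
Reagents that add atoms: none
Why: Dess–Martin oxidation takes the primary alcohol to the aldehyde and the secondary alcohol to the methyl ketone in one operation, erasing the carbinol stereocentre that steered step 2.

Step 18
Reactants: 26 2,2,6-trimethyl-4H-1,3-dioxin-4-one
Product: 27 diethyl [(2,2-dimethyl-4-oxo-4H-1,3-dioxin-6-yl)methyl]phosphonate
Conditions: LiN(i-Pr)2 (2.1 equiv), THF, −78 °C; (EtO)2P(O)Cl; 1 M HCl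
Reagents that add atoms: diethyl chlorophosphate (CCOP(=O)(Cl)OCC)
Why: γ-Deprotonation gives the vinylogous enolate, which is C-phosphorylated at the methyl carbon, the second equivalent of base absorbing the more acidic product.

Step 19
Reactants: 25 keto aldehyde; 27 diethyl [(2,2-dimethyl-4-oxo-4H-1,3-dioxin-6-yl)methyl]phosphonate
Product: 28 dienyl dioxinone
Conditions: 27 (1.5 equiv), LiN(SiMe3)2 (1.45 equiv), THF, −78 °C; then 25, −78 → 0 °C
Reagents that add atoms: none
Why: Horner–Wadsworth–Emmons reaction of the stabilized anion is E-selective and takes the aldehyde in preference to the hindered methyl ketone.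

Step 20
Reactants: 28 dienyl dioxinone
Product: 31 17-membered β-ketoamide macrolactam, via ammonium trifluoroacetate 29 (not isolated), via acylketene 30 (not isolated)
Conditions: CF3CO2H/CH2Cl2 (1:4), 0 °C; evaporate; slow addition to Et3N (5 equiv), PhMe, 110 °C (0.5 mM)
Reagents that add atoms: none
Why: Acidolysis frees the α-amine, and thermal retro-[4+2] fragmentation of the dioxinone expels acetone to give an acylketene that the amine captures intramolecularly under high dilution (macrolactamization).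

Step 21
Reactants: 31 17-membered β-ketoamide macrolactam
Product: 32 target CNP0320820.1
Conditions: KOt-Bu (2.2 equiv), t-BuOH/THF, 0 °C → rt, 20 min; 1 M HCl
Reagents that add atoms: none
Why: Lacey–Dieckmann condensation of the β-ketoamide enolate onto the methyl ester closes the 3-acyltetramic acid, and the acidic product consumes the base so the amino acid and acetyl-bearing stereocentres are not epimerized.

## Compound list

1 | ethyl (3S)-3-hydroxybutanoate | CCOC(=O)C[C@H](C)O | starting material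
2 | (Z)-but-2-en-1-ol | C/C=C\CO | starting material
3 | (Z)-but-2-en-1-yl (3S)-3-hydroxybutanoate | C/C=C\COC(=O)C[C@H](C)O | intermediate
4 | (2S,3R)-2-[(1S)-1-hydroxyethyl]-3-methylpent-4-enoic acid | OC(=O)[C@H]([C@@H](O)C)[C@H](C)C=C | intermediate
5 | dihydroxy acid: (2S,3R)-5-hydroxy-2-[(1S)-1-hydroxyethyl]-3-methylpentanoic acid | OC(=O)[C@H]([C@@H](O)C)[C@H](C)CCO | intermediate
6 | (3S,4R)-3-[(1S)-1-hydroxyethyl]-4-methyloxan-2-one | O=C1OCC[C@@H](C)[C@H]1[C@@H](O)C | intermediate
7 | (3S,4R)-4-methyl-3-[(1S)-1-(triethylsilyloxy)ethyl]oxan-2-one | O=C1OCC[C@@H](C)[C@H]1[C@@H](O[Si](CC)(CC)CC)C | intermediate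
8 | methyl (2E,4E)-hexa-2,4-dienoate | C/C=C/C=C/C(=O)OC | starting material
9 | methyl (2E,4E)-6-bromohexa-2,4-dienoate | BrC/C=C/C=C/C(=O)OC | intermediate
10 | methyl (2E,4E)-6-(diethoxyphosphoryl)hexa-2,4-dienoate | CCOP(=O)(OCC)C/C=C/C=C/C(=O)OC | intermediate
11 | lactol: (3S,4R)-4-methyl-3-[(1S)-1-(triethylsilyloxy)ethyl]oxan-2-ol, formed as its aluminium alkoxide, both anomers | OC1OCC[C@@H](C)[C@H]1[C@@H](O[Si](CC)(CC)CC)C | intermediate
12 | methyl (2E,4E,6E,8R,9R)-11-hydroxy-9-methyl-8-[(1S)-1-(triethylsilyloxy)ethyl]undeca-2,4,6-trienoate | OCC[C@@H](C)[C@@H]([C@@H](O[Si](CC)(CC)CC)C)/C=C/C=C/C=C/C(=O)OC | intermediate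
13 | aldehyde: methyl (2E,4E,6E,8R,9R)-9-methyl-11-oxo-8-[(1S)-1-(triethylsilyloxy)ethyl]undeca-2,4,6-trienoate | O=CC[C@@H](C)[C@@H]([C@@H](O[Si](CC)(CC)CC)C)/C=C/C=C/C=C/C(=O)OC | intermediate
14 | methyl (2E,4E,6E,8R,9R,11E)-9-methyl-13-oxo-8-[(1S)-1-(triethylsilyloxy)ethyl]trideca-2,4,6,11-tetraenoate | O=C/C=C/C[C@@H](C)[C@@H]([C@@H](O[Si](CC)(CC)CC)C)/C=C/C=C/C=C/C(=O)OC | intermediate
15 | trans-fused hydrindene aldehyde (rings A and B): methyl (E)-3-{4-formyl-2-methyl-1-[(1S)-1-(triethylsilyloxy)ethyl]-2,3,3a,4,5,7a-hexahydro-1H-inden-5-yl}prop-2-enoate; H-3a/H-7a trans, 4-CHO and 5-alkenyl cis to each other and to H-3a, 1-substituent cis to H-7a and to 2-CH3 | C[C@H](O[Si](CC)(CC)CC)[C@H]1[C@@H]2C=C[C@H](/C=C/C(=O)OC)[C@H](C=O)[C@H]2C[C@H]1C | intermediate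
16 | hydrindene enal–enoate: as 15 with the 4-formyl group replaced by (E)-3-oxoprop-1-enyl | C[C@H](O[Si](CC)(CC)CC)[C@H]1[C@@H]2C=C[C@H](/C=C/C(=O)OC)[C@H](/C=C/C=O)[C@H]2C[C@H]1C | intermediate
17 | tricyclic aldehyde–ester (rings A, B and C): as-indacene core, A/B trans, B/C cis; ring C carries CH2CO2Me (next to the allylic ring-fusion CH, cis to its H) and CHO (on the next carbon, trans to CH2CO2Me); ring A as in 15 | C[C@H](O[Si](CC)(CC)CC)[C@H]1[C@@H]2C=C[C@@H]3[C@@H](CC(=O)OC)[C@H](C=O)C[C@@H]3[C@H]2C[C@H]1C | intermediate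
18 | silyl lactol: 17 with the CHO and CH2CO2Me arms joined as a trans-fused tetrahydropyran-2-ol, both anomers | C[C@H](O[Si](CC)(CC)CC)[C@H]1[C@@H]2C=C[C@@H]3[C@H]4CC(O)OC[C@@H]4C[C@@H]3[C@H]2C[C@H]1C | intermediate
19 | lactol diol: 18 with the silyl ether cleaved to the (1S)-1-hydroxyethyl group | C[C@H](O)[C@H]1[C@@H]2C=C[C@@H]3[C@H]4CC(O)OC[C@@H]4C[C@@H]3[C@H]2C[C@H]1C | intermediate
20 | Nα-Boc-L-ornithine | CC(C)(C)OC(=O)N[C@@H](CCCN)C(=O)O | starting material
21 | Nα-Boc-Nδ-(bromoacetyl)-L-ornithine | CC(C)(C)OC(=O)N[C@@H](CCCNC(=O)CBr)C(=O)O | intermediate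
22 | methyl Nα-Boc-Nδ-(bromoacetyl)-L-ornithinate | CC(C)(C)OC(=O)N[C@@H](CCCNC(=O)CBr)C(=O)OC | intermediate
23 | methyl Nα-Boc-Nδ-[2-(diphenoxyphosphoryl)acetyl]-L-ornithinate | CC(C)(C)OC(=O)N[C@@H](CCCNC(=O)CP(=O)(Oc1ccccc1)Oc1ccccc1)C(=O)OC | intermediate
24 | (Z)-enamide diol: ring C carries CH2OH and the (Z)-CH2CH=CHC(=O)NH(CH2)3CH(NHBoc)CO2Me arm; ring A carries (1S)-1-hydroxyethyl | C[C@H](O)[C@H]1[C@@H]2C=C[C@@H]3[C@@H](C/C=C\C(=O)NCCC[C@H](NC(=O)OC(C)(C)C)C(=O)OC)[C@H](CO)C[C@@H]3[C@H]2C[C@H]1C | intermediate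
25 | keto aldehyde: 24 with CH2OH oxidized to CHO and the hydroxyethyl group to acetyl | CC(=O)[C@H]1[C@@H]2C=C[C@@H]3[C@@H](C/C=C\C(=O)NCCC[C@H](NC(=O)OC(C)(C)C)C(=O)OC)[C@H](C=O)C[C@@H]3[C@H]2C[C@H]1C | intermediate
26 | 2,2,6-trimethyl-4H-1,3-dioxin-4-one | CC1=CC(=O)OC(C)(C)O1 | starting material
27 | diethyl [(2,2-dimethyl-4-oxo-4H-1,3-dioxin-6-yl)methyl]phosphonate | CCOP(=O)(OCC)CC1=CC(=O)OC(C)(C)O1 | intermediate
28 | dienyl dioxinone: 25 with CHO converted into (E)-CH=CH-(2,2-dimethyl-4-oxo-4H-1,3-dioxin-6-yl) | CC(=O)[C@H]1[C@@H]2C=C[C@@H]3[C@@H](C/C=C\C(=O)NCCC[C@H](NC(=O)OC(C)(C)C)C(=O)OC)[C@H](/C=C/C4=CC(=O)OC(C)(C)O4)C[C@@H]3[C@H]2C[C@H]1C | intermediate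
29 | ammonium trifluoroacetate: 28 with the Boc group removed | CC(=O)[C@H]1[C@@H]2C=C[C@@H]3[C@@H](C/C=C\C(=O)NCCC[C@H]([NH3+])C(=O)OC)[C@H](/C=C/C4=CC(=O)OC(C)(C)O4)C[C@@H]3[C@H]2C[C@H]1C.[O-]C(=O)C(F)(F)F | intermediate
30 | acylketene: free amine with the dioxinone opened to (E)-CH=CH-C(=O)-CH=C=O | CC(=O)[C@H]1[C@@H]2C=C[C@@H]3[C@@H](C/C=C\C(=O)NCCC[C@H](N)C(=O)OC)[C@H](/C=C/C(=O)C=C=O)C[C@@H]3[C@H]2C[C@H]1C | intermediate
31 | 17-membered β-ketoamide macrolactam (Z-enamide, E-enone, ornithine methyl ester) | CC(=O)[C@H]1[C@@H]2C=C[C@@H]3[C@H]4C/C=C\C(=O)NCCC[C@@H](C(=O)OC)NC(=O)CC(=O)/C=C/[C@@H]4C[C@@H]3[C@H]2C[C@H]1C | intermediate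
32 | target CNP0320820.1 | CC(=O)[C@H]1[C@@H]2C=C[C@@H]3[C@H]4C/C=C\C(=O)NCCC[C@@H]5NC(=O)C(=C5O)C(=O)/C=C/[C@@H]4C[C@@H]3[C@H]2C[C@H]1C | target

## Step count and risks

Total step count: 21. Longest linear sequence: 15 steps (steps 1–4, 7–12, 16, 17, 19–21).

Most likely to fail:

Step 2. Yield and the 2,3-anti selectivity of the dianion Claisen with a Z-crotyl group are the weak points. Fallback: starting again from 1, transesterify with (E)-but-2-en-1-ol (Ti(OEt)4) to (E)-but-2-en-1-yl (3S)-3-hydroxybutanoate F1 and silylate (Et3SiCl, imidazole) to (E)-but-2-en-1-yl (3S)-3-(triethylsilyloxy)butanoate F2. A conventional Ireland–Claisen rearrangement (LiN(i-Pr)2, Me3SiCl, THF, −78 °C → rt) then gives (2S,3R)-3-methyl-2-[(1S)-1-(triethylsilyloxy)ethyl]pent-4-enoic acid F3: the non-chelated E(O)-enolate with the E-crotyl chair delivers the same 2,3-anti relationship, and the in-plane silyloxy group directs attack anti to the carbinol methyl. AcOH/THF/H2O removes the silyl group and the route is rejoined at 4.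

Step 11. The enamine may be too weak a nucleophile for the enoate, giving only the reduced open-chain aldehyde. Fallback: from 16, a PMe3-catalysed Rauhut–Currier cyclization (phosphine adds to the enal, the enolate attacks the enoate, phosphine is expelled) gives the ring C cyclopentene carbaldehyde F4. Iminium transfer hydrogenation of that enal (Hantzsch ester, dibenzylammonium trifluoroacetate), with equilibration of the formyl group to trans, comes back at 17.

Step 16. Z-selectivity of a secondary phosphonoacetamide on a lactol is the least precedented olefination here. Fallback: from 19, Still–Gennari olefination with methyl bis(2,2,2-trifluoroethyl)phosphonoacetate (KN(SiMe3)2, 18-crown-6, THF, −78 °C) gives the (Z)-methyl enoate diol F5 and LiOH hydrolysis the (Z)-enoic acid diol F6. EDC/N-hydroxysuccinimide converts it to the N-succinimidyl (Z)-enoate F7, which acylates the δ-amine of 20 (NaHCO3, THF/H2O) to the amide acid F8; Me3SiCHN2 esterification comes back at 24.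

Further compounds
F1 | step 2 | (E)-but-2-en-1-yl (3S)-3-hydroxybutanoate | C/C=C/COC(=O)C[C@H](C)O
F2 | step 2 | (E)-but-2-en-1-yl (3S)-3-(triethylsilyloxy)butanoate | C/C=C/COC(=O)C[C@H](C)O[Si](CC)(CC)CC
F3 | step 2 | (2S,3R)-3-methyl-2-[(1S)-1-(triethylsilyloxy)ethyl]pent-4-enoic acid | OC(=O)[C@H]([C@@H](O[Si](CC)(CC)CC)C)[C@H](C)C=C
F4 | step 11 | ring C cyclopentene carbaldehyde (Rauhut–Currier product of 16) | C[C@H](O[Si](CC)(CC)CC)[C@H]1[C@@H]2C=C[C@@H]3[C@@H](CC(=O)OC)C(C=O)=C[C@@H]3[C@H]2C[C@H]1C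
F5 | step 16 | (Z)-methyl enoate diol | C[C@H](O)[C@H]1[C@@H]2C=C[C@@H]3[C@@H](C/C=C\C(=O)OC)[C@H](CO)C[C@@H]3[C@H]2C[C@H]1C
F6 | step 16 | (Z)-enoic acid diol | C[C@H](O)[C@H]1[C@@H]2C=C[C@@H]3[C@@H](C/C=C\C(=O)O)[C@H](CO)C[C@@H]3[C@H]2C[C@H]1C
F7 | step 16 | N-succinimidyl (Z)-enoate | C[C@H](O)[C@H]1[C@@H]2C=C[C@@H]3[C@@H](C/C=C\C(=O)ON4C(=O)CCC4=O)[C@H](CO)C[C@@H]3[C@H]2C[C@H]1C
F8 | step 16 | (Z)-enamide diol with free ornithine carboxylic acid | C[C@H](O)[C@H]1[C@@H]2C=C[C@@H]3[C@@H](C/C=C\C(=O)NCCC[C@H](NC(=O)OC(C)(C)C)C(=O)O)[C@H](CO)C[C@@H]3[C@H]2C[C@H]1C
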